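**Retrosynthetic overview**
1. The 14-membered ring is closed last, at the unactivated C14–C1 sp3–sp2 bond. Zinc inserts selectively into the alkyl iodide, then an intramolecular Negishi coupling engages the vinyl bromide. The usual closures (HWE or Stille at the dienoate, RCM/NHK, late lactonisation) are avoided.
2. C4 is a one-carbon linchpin. The commercial Still–Gennari phosphonate adds (Michael) to a C7 vinyl ketone to form C4–C5, then olefinates a (Z)-β-bromoenal to form (Z)-C3=C4.
3. C1=C2 geometry comes from trans-hydroalumination/bromination of a propargylic alcohol and is carried through with retention.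
4. The seven-membered lactone is formed first, by RCM of a 2-(2-chloroethyl)acrylate of the tertiary alcohol. The ring enforces C11=C12 geometry.
5. C8 (S) comes from (R)-2-methylglycidol by epoxide opening at CH2. Ring order: lactone (step 5), then carbocycle (step 15).

Assumption: cembrane numbering is used (C1 bears iPr, C4 bears CO2Me = C18, C7 = ketone, C8 = stereocentre, C20 = lactone C=O). The SMILES gives 8S, ester cis to C2, and iPr trans to C3.
Assumption: (R)-2-methylglycidol is purchased. It is also available in one step by Sharpless epoxidation of methallyl alcohol with D-(–)-DIPT.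

**Step 1**
Reactants: 1 (R)-2-methylglycidol; 2 allylmagnesium chloride
Product: 3 (2S)-2-methylhex-5-ene-1,2-diol
Conditions: allylMgCl (3 equiv), CuI (10 mol %), THF, –40 → 0 °C
Reagents that add atoms: allylmagnesium chloride, C=CC[Mg]Cl
Why: Cu-catalysed epoxide opening occurs at the unhindered CH2, so the C8–O bond is untouched and the purchased configuration becomes 8S (the descriptor changes only through CIP priorities).

**Step 2**
Reactants: 3
Product: 4 (2S)-2-methyl-1-(triethylsilyloxy)hex-5-en-2-ol
Conditions: TESCl (1.05 equiv), imidazole, CH2Cl2, 0 °C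
Reagents that add atoms: chlorotriethylsilane, CC[Si](Cl)(CC)CC
Why: Selective silylation takes the primary OH and leaves the hindered tertiary OH free.

**Step 3**
Reactants: 5 α-methylene-γ-butyrolactone (tulipalin A)
Product: 6 4-chloro-2-methylidenebutanoyl chloride
Conditions: SOCl2 (1.5 equiv), ZnCl2 (5 mol %), BHT (cat.), 65 °C; distil
Reagents that add atoms: thionyl chloride, O=S(Cl)Cl
Why: This is a ZnCl2-catalysed chlorinative lactone opening (chloride SN2 at O–CH2, then acid chloride formation), the same reaction type that converts butyrolactone to 4-chlorobutyryl chloride; BHT suppresses acrylate polymerisation.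

**Step 4**
Reactants: 4; 6
Product: 7 (2S)-2-methyl-1-(triethylsilyloxy)hex-5-en-2-yl 4-chloro-2-methylidenebutanoate
Conditions: Et3N, DMAP (0.5 equiv), CH2Cl2, 0 → 40 °C
Reagents that add atoms: 6 (acyl donor), C=C(CCCl)C(=O)Cl
Why: DMAP-catalysed acylation of a tertiary alcohol with an acid chloride; the alkyl chloride and TES ether are inert and C8 is not involved.

**Step 5**
Reactants: 7
Product: 8 (7S)-3-(2-chloroethyl)-7-methyl-7-[(triethylsilyloxy)methyl]-6,7-dihydrooxepin-2(5H)-one
Conditions: Hoveyda–Grubbs II (7.5 mol %), 1,4-benzoquinone (15 mol %), toluene (5 mM), 80 °C, Ar sparge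
Reagents that add atoms: none (ethylene is lost)
Why: In this ring-closing metathesis the catalyst loads on the monosubstituted alkene and closes onto the 1,1-disubstituted acrylate, helped by the quaternary C8; the seven-membered ring forces C20 cis to C10.

**Step 6**
Reactants: 8
Product: 9 the corresponding 3-(2-iodoethyl) lactone
Conditions: NaI (10 equiv), acetone, reflux
Reagents that add atoms: sodium iodide, [Na+].[I-]
Why: Finkelstein exchange on a primary chloride; it is done early so that iodide never meets the isomerisable dienoate.

**Step 7**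
Reactants: 9
Product: 10 (2S)-6-(2-iodoethyl)-2-methyl-7-oxo-2,3,4,7-tetrahydrooxepine-2-carbaldehyde
Conditions: (COCl)2 (4 equiv), DMSO (8 equiv), CH2Cl2, –78 → –35 °C; Et3N, → 0 °C
Reagents that add atoms: none
Why: Swern oxidation acts directly on a primary TES ether (in situ desilylation, then oxidation); the α-carbon is quaternary and cannot epimerise, and the alkyl iodide is inert at these temperatures.

**Step 8**
Reactants: 10; 11 vinylmagnesium bromide
Product: 12 (7S)-7-(1-hydroxyprop-2-enyl)-3-(2-iodoethyl)-7-methyl-6,7-dihydrooxepin-2(5H)-one (C7 epimers)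
Conditions: vinylMgBr (1.15 equiv), THF, –78 °C; AcOH quench at –78 °C
Reagents that add atoms: vinylmagnesium bromide, C=C[Mg]Br
Why: Grignard 1,2-addition to the aldehyde is far faster than attack on the hindered enoate lactone, the cold quench prevents acyl migration, and the new C7 centre is erased in step 9.

**Step 9**
Reactants: 12
Product: 13 (7S)-7-acryloyl-3-(2-iodoethyl)-7-methyl-6,7-dihydrooxepin-2(5H)-one
Conditions: Dess–Martin periodinane, NaHCO3, CH2Cl2, 0 °C → rt; used crude
Reagents that add atoms: none
Why: A neutral Dess–Martin oxidation of the allylic alcohol gives the vinyl ketone (C5=C6–C7=O).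

**Step 10**
Reactants: 13; 14 methyl bis(2,2,2-trifluoroethyl)phosphonoacetate
Product: 15 methyl 2-[bis(2,2,2-trifluoroethoxy)phosphoryl]-5-[(2S)-6-(2-iodoethyl)-2-methyl-7-oxo-2,3,4,7-tetrahydrooxepin-2-yl]-5-oxopentanoate (C4 epimers)
Conditions: 14 (1.5 equiv), Cs2CO3 (10 mol %), THF, –20 → 0 °C
Reagents that add atoms: 14, COC(=O)CP(=O)(OCC(F)(F)F)OCC(F)(F)F
Why: Base-catalysed Michael addition of the stabilised phosphonate carbanion to the unsubstituted enone terminus forms C4–C5; it outruns SN2 at the iodide, and excess 14 prevents double addition.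

**Step 11**
Reactants: 16 3-methylbut-1-yne; 17 paraformaldehyde
Product: 18 4-methylpent-2-yn-1-ol
Conditions: n-BuLi, THF, –78 °C; (CH2O)n, → rt
Reagents that add atoms: formaldehyde (as paraformaldehyde), C=O
Why: Lithium acetylide hydroxymethylation.

**Step 12**
Reactants: 18
Product: 19 (Z)-3-bromo-4-methylpent-2-en-1-ol
Conditions: Red-Al (1.6 equiv), THF, 0 °C → rt; EtOAc; NBS, –78 → 0 °C
Reagents that add atoms: N-bromosuccinimide, O=C1CCC(=O)N1Br
Why: Alkoxide-directed trans-hydroalumination gives the cyclic vinylalanate (Al on C1, cis to CH2O), and bromodealumination with retention places Br cis to C3, which fixes the future C14/C3 cis relationship of C1=C2.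

**Step 13**
Reactants: 19
Product: 20 (Z)-3-bromo-4-methylpent-2-enal
Conditions: MnO2 (20 equiv), CH2Cl2, rt, dark; used fresh
Reagents that add atoms: none
Why: MnO2 allylic oxidation under neutral conditions preserves the Z geometry.

**Step 14**
Reactants: 15; 20
Product: 21 methyl (2Z,4Z)-5-bromo-2-{3-[(2S)-6-(2-iodoethyl)-2-methyl-7-oxo-2,3,4,7-tetrahydrooxepin-2-yl]-3-oxopropyl}-6-methylhepta-2,4-dienoate
Conditions: KHMDS (1.0 equiv), 18-crown-6 (4 equiv), THF, –78 °C; then 20
Reagents that add atoms: none beyond 15 and 20
Why: In this Still–Gennari olefination the trifluoroethyl phosphonate makes elimination fast and irreversible from the kinetic adduct, so CO2Me ends cis to C2 (C5 trans); one equivalent of base removes only the most acidic C4–H, and 1,2-attack is preferred over the iPr-shielded β-carbon of 20.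

**Step 15**
Reactants: 21
Product: 22 ketoemblide
Conditions: (i) Zn dust (BrCH2CH2Br/TMSCl-activated), LiCl, THF, 25 °C; (ii) syringe-pump addition to Pd-PEPPSI-IPent (15 mol %), THF–NMP (final 1 mM), 45 °C
Reagents that add atoms: none
Why: Proposed new method: Zn/LiCl inserts into the primary C14–I bond while the vinyl C–Br, ketone, esters and lactone are tolerated; Pd(0) then adds to C1–Br, and intramolecular transmetalation and reductive elimination with retention close the 14-membered ring with C14 cis to C3, the bulky NHC ligand disfavouring β-hydride elimination and slow addition suppressing oligomers. The closest known reaction types are intermolecular alkyl–alkenyl Negishi coupling and B-alkyl Suzuki macrocyclisation onto trisubstituted vinyl halides.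

**Compound list**
1 | (R)-2-methylglycidol | C[C@@]1(CO)CO1 | starting material
2 | allylmagnesium chloride | C=CC[Mg]Cl | starting material
3 | (2S)-2-methylhex-5-ene-1,2-diol | C=CCC[C@](C)(O)CO | intermediate
4 | primary TES ether of 3 | C=CCC[C@](C)(O)CO[Si](CC)(CC)CC | intermediate
5 | α-methylene-γ-butyrolactone | C=C1CCOC1=O | starting material
6 | 4-chloro-2-methylidenebutanoyl chloride | C=C(CCCl)C(=O)Cl | intermediate
7 | tertiary 2-(2-chloroethyl)acrylate ester | C=CCC[C@](C)(OC(=O)C(=C)CCCl)CO[Si](CC)(CC)CC | intermediate
8 | chloroethyl oxepinone | ClCCC1=CCC[C@](C)(OC1=O)CO[Si](CC)(CC)CC | intermediate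
9 | iodoethyl oxepinone | ICCC1=CCC[C@](C)(OC1=O)CO[Si](CC)(CC)CC | intermediate
10 | C7 aldehyde | ICCC1=CCC[C@](C)(OC1=O)C=O | intermediate
11 | vinylmagnesium bromide | C=C[Mg]Br | starting material
12 | C7 allylic alcohol (epimers) | ICCC1=CCC[C@](C)(OC1=O)C(O)C=C | intermediate
13 | vinyl ketone | ICCC1=CCC[C@](C)(OC1=O)C(=O)C=C | intermediate
14 | methyl bis(2,2,2-trifluoroethyl)phosphonoacetate | COC(=O)CP(=O)(OCC(F)(F)F)OCC(F)(F)F | starting material
15 | Michael adduct phosphonate (C4 epimers) | ICCC1=CCC[C@](C)(OC1=O)C(=O)CCC(C(=O)OC)P(=O)(OCC(F)(F)F)OCC(F)(F)F | intermediate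
16 | 3-methylbut-1-yne | CC(C)C#C | starting material
17 | paraformaldehyde (formaldehyde) | C=O | starting material
18 | 4-methylpent-2-yn-1-ol | CC(C)C#CCO | intermediate
19 | (Z)-3-bromo-4-methylpent-2-en-1-ol | OC/C=C(\Br)C(C)C | intermediate
20 | (Z)-3-bromo-4-methylpent-2-enal | O=C/C=C(\Br)C(C)C | intermediate
21 | (2Z,4Z)-bromodienoate alkyl iodide | ICCC1=CCC[C@](C)(OC1=O)C(=O)CC/C(C(=O)OC)=C/C=C(\Br)C(C)C | intermediate
22 | ketoemblide | COC(=O)/C1=C\C=C(\C(C)C)CCC2=CCC[C@](C)(OC2=O)C(=O)CC1 | target

**Total steps:** 15
**Longest linear sequence:** 11 (steps 1, 2, 4–10, 14, 15)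

**Steps most likely to fail**
1. **Step 15.** The risks are oligomerisation, β-hydride elimination and a hindered C1–Br.
   - Fallback: reverse the order of events. Couple the zinc reagent from 9 intermolecularly with the TBS ether of 19, then build the phosphonate as in steps 7–10. Unmask and oxidise C3 to the enal, then close the ring by intramolecular Still–Gennari olefination at C3=C4.
2. **Step 5.** A trisubstituted seven-membered enoate is a demanding RCM product.
   - Fallback: form the ring by olefination instead. Esterify 4 with 2-(diethoxyphosphoryl)-4-(silyloxy)butanoic acid and ozonise the terminal alkene. Close the ring by intramolecular HWE (LiCl/DBU), where the ring enforces geometry, then convert the silyl ether to the iodide.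
3. **Step 14.** The risks are Z-selectivity and competing addition–elimination on the β-bromoenal.
   - Fallback: set the geometry mechanistically. A Pd(OAc)2/LiBr/AcOH trans-bromopalladation/conjugate addition of methyl propiolate to 13 gives the (Z)-β-bromoacrylate with C4–C5 already formed. Join C2–C3 by chemoselective Stille coupling with (Z)-tributyl(2-bromo-3-methylbut-1-enyl)stannane to reach 21.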